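**Plan**

- Retrosynthesis: first cut the CH2–aryl bond between ring A (butyrylfilicinic ring) and ring B (aromatic ring), then the aryl–butyryl bond of ring B. Last, cut two ring bonds of ring C (propionylfilicinic ring): the bond from its ring C=O to the carbon that carries the bridge CH2, and the bond from the propionyl-bearing carbon to the enol carbon next to C(CH3)2.
- Enabling feature: ring C is a 1,3,5-trioxygenated six-membered ring with a quaternary C(CH3)2 ring carbon, that is, a folded 3,5,7-triketo ester. The quaternary carbon leaves the keto ester precursor only one enolisable α-carbon and makes its ester the only non-enolisable acyl electrophile.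
- Forward: ring B is bought as its tribenzyl ether and receives the C3 side chain. Ring C is then annulated onto that chain in one operation with a propionylketene donor (a β-keto thioester made by crossed Claisen condensation), so the right-hand bridge CH2 is in place before ring C exists.
- Ring B is then butyrylated and debenzylated. Ring A, made separately from phloroglucinol, is attached last through its Mannich base.
- Stereochemistry: the target has no stereocentre, so nothing needs control.

Key step: step 6

Assumption: 1,3,5-tris(benzyloxy)benzene 5 is taken as purchasable, and all enolised triketone rings are drawn in the tautomer of the target SMILES.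

**Route**

Step 1
Reactants: 1 methyl isobutyrate; 2 3-chloropropanoyl chloride
Product: 3 methyl 5-chloro-2,2-dimethyl-3-oxopentanoate
Conditions: LiN(i-Pr)2 (1.05 equiv), THF, −78 °C; enolate solution added to 2 (1.2 equiv) in THF, −78 °C; aq. NH4Cl
Reagents that add atoms: none
Why: Crossed Claisen C-acylation of a lithium ester enolate by an acid chloride; the product has no hydrogen between its carbonyls, and inverse addition at low temperature should keep the enolate from eliminating HCl from the product.

Step 2
Reactants: 3 methyl 5-chloro-2,2-dimethyl-3-oxopentanoate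
Product: 4 methyl 2,2-dimethyl-3-oxopent-4-enoate
Conditions: Et3N (1.2 equiv), Et2O, 0 °C; filtration; used at once
Reagents that add atoms: none
Why: E1cB dehydrochlorination of a β-chloro ketone should give the vinyl ketone, which is used fresh to avoid polymerisation.

Step 3
Reactants: 4 methyl 2,2-dimethyl-3-oxopent-4-enoate; 5 1,3,5-tris(benzyloxy)benzene
Product: 6 methyl 2,2-dimethyl-3-oxo-5-[2,4,6-tris(benzyloxy)phenyl]pentanoate
Conditions: Sc(OSO2CF3)3 (5 mol %), 5 (2 equiv), MeCN–CH2Cl2, 0 °C → rt
Reagents that add atoms: none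
Why: Lewis-acid-catalysed Friedel–Crafts conjugate addition of an electron-rich arene to a vinyl ketone; the three free positions of 5 are equivalent and excess arene should limit double alkylation.

Step 4
Reactants: 7 1H-benzotriazole; 8 propionyl chloride
Product: 9 1-(1H-benzotriazol-1-yl)propan-1-one
Conditions: Et3N (1.1 equiv), CH2Cl2, 0 °C → rt; aq. NaHCO3 wash
Reagents that add atoms: none
Why: N-acylation of benzotriazole by an acid chloride should give the stable N-acylbenzotriazole, an acyl donor mild enough for soft-enolisation chemistry.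

Step 5
Reactants: 9 1-(1H-benzotriazol-1-yl)propan-1-one; 10 S-phenyl thioacetate
Product: 11 S-phenyl 3-oxopentanethioate
Conditions: MgBr2·OEt2 (2.5 equiv), i-Pr2NEt (3 equiv), CH2Cl2, rt; 1 M HCl
Reagents that add atoms: none
Why: Crossed Claisen condensation by soft enolisation: the magnesium-coordinated thioester is deprotonated by the amine and C-acylated by the N-acylbenzotriazole, and the product rests as its magnesium chelate, which should protect it from a second acylation and from loss of thiophenolate.

Step 6
Reactants: 6 methyl 2,2-dimethyl-3-oxo-5-[2,4,6-tris(benzyloxy)phenyl]pentanoate; 11 S-phenyl 3-oxopentanethioate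
Product: 14 3,5-dihydroxy-4,4-dimethyl-2-propanoyl-6-{[2,4,6-tris(benzyloxy)phenyl]methyl}cyclohexa-2,5-dien-1-one, via propionylketene 12 (not isolated), via open-chain triketo ester 13 (not isolated)
Conditions: 6, NaN(SiMe3)2 (1.05 equiv), THF, −78 °C; Na enolate of 11 (1.3 equiv, from NaN(SiMe3)2, THF, −78 °C) added slowly, −78 → 25 °C; then NaN(SiMe3)2 (1.1 equiv), 50 °C; 1 M HCl
Reagents that add atoms: none
Why: Proposed new method: the sodium enolate of 11 should lose thiophenolate by E1cB on warming to give propionylketene 12, and the enolate of 6, which can form only on the CH2 side because the other α-carbon is the quaternary C(CH3)2, should add through carbon to the ketene carbonyl to give the enolate of triketo ester 13; the second charge of base then makes the triketone dianion, whose carbon between the propionyl group and the new ketone attacks the non-enolisable methyl ester and expels methoxide. The closest known reaction types are the Lacey–Dieckmann synthesis of 3-acyltetramic acids (acylketene acylation of a heteroatom, then Dieckmann closure) and the Claisen cyclisation of 3,5,7-triketo esters to acylphloroglucinols; the new element is a ketone enolate carbon as the acceptor of the ketene. Ring C closes by a 6-(enolexo)-exo-trig Dieckmann acyl substitution. No stereocentre is created, since the one stereocentre of 13 lies between two carbonyls and is lost on enolisation. The step needs C- over O-acylation and Claisen over aldol closure: C-attack is expected for a sodium enolate in THF, no stabilised carbanion of 13 can reach a ketone through a six-membered ring, an amide base instead of an alkoxide avoids retro-Claisen cleavage of 6, and any O-acylated or lactone by-path should be reopened by the released methoxide and drain to the very stable β-triketone anion of 14.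

Step 7
Reactants: 14 3,5-dihydroxy-4,4-dimethyl-2-propanoyl-6-{[2,4,6-tris(benzyloxy)phenyl]methyl}cyclohexa-2,5-dien-1-one; 15 butyric acid
Product: 17 2-{[3-butanoyl-2,4,6-tris(benzyloxy)phenyl]methyl}-3,5-dihydroxy-4,4-dimethyl-6-propanoylcyclohexa-2,5-dien-1-one, via butanoic trifluoroacetic anhydride 16 (not isolated)
Conditions: (CF3CO)2O (3 equiv), 15 (2 equiv), CH2Cl2, 0 °C → rt; then aq. NaHCO3–MeOH, rt
Reagents that add atoms: none
Why: Friedel–Crafts acylation by a mixed anhydride without a metal Lewis acid; the tri-alkoxy ring carries the only free nucleophilic carbons (two equivalent positions), the first acyl group deactivates it against a second, and enol esters formed on ring C should hydrolyse in the work-up.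

Step 8
Reactants: 17 2-{[3-butanoyl-2,4,6-tris(benzyloxy)phenyl]methyl}-3,5-dihydroxy-4,4-dimethyl-6-propanoylcyclohexa-2,5-dien-1-one
Product: 18 2-[(3-butanoyl-2,4,6-trihydroxyphenyl)methyl]-3,5-dihydroxy-4,4-dimethyl-6-propanoylcyclohexa-2,5-dien-1-one
Conditions: H2 (1 atm), Pd/C (10 wt %), EtOAc–MeOH, rt
Reagents that add atoms: none
Why: Hydrogenolysis of the three benzyl aryl ethers under neutral conditions; the hindered chelated aryl ketone and the enolised triketone ring should not be reduced.

Step 9
Reactants: 19 phloroglucinol; 20 butyryl chloride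
Product: 21 1-(2,4,6-trihydroxyphenyl)butan-1-one
Conditions: AlCl3 (3.5 equiv), PhNO2–CH2Cl2, 0 °C → rt; ice/1 M HCl
Reagents that add atoms: none
Why: Friedel–Crafts acylation of phloroglucinol, which should stop at the mono-ketone because the acyl group deactivates the ring.

Step 10
Reactants: 21 1-(2,4,6-trihydroxyphenyl)butan-1-one
Product: 23 2-butanoyl-3,5-dihydroxy-4,4-dimethylcyclohexa-2,5-dien-1-one, via C-monomethylated ketone 22 (not isolated)
Conditions: NaOMe (3 equiv), MeI (2.2 equiv), MeOH, 0 °C → rt; 1 M HCl
Reagents that add atoms: iodomethane, CI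
Why: Dearomatising double C-methylation of an acylphloroglucinol polyanion; the once-methylated ring carbon is the most nucleophilic site, and the gem-dimethyl trione anion formed is less reactive, which should favour the filicinic acid pattern.

Step 11
Reactants: 23 2-butanoyl-3,5-dihydroxy-4,4-dimethylcyclohexa-2,5-dien-1-one
Product: 24 2-butanoyl-6-[(dimethylamino)methyl]-3,5-dihydroxy-4,4-dimethylcyclohexa-2,5-dien-1-one
Conditions: Eschenmoser's salt (1.05 equiv), i-Pr2NEt (1.05 equiv), CH2Cl2, 0 °C → rt
Reagents that add atoms: N,N-dimethylmethyleneiminium iodide (Eschenmoser's salt), C=[N+](C)C.[I-]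
Why: Mannich aminomethylation at the single free ring carbon of the enolised trione, with a preformed iminium salt to avoid formaldehyde-mediated dimerisation.

Step 12
Reactants: 18 2-[(3-butanoyl-2,4,6-trihydroxyphenyl)methyl]-3,5-dihydroxy-4,4-dimethyl-6-propanoylcyclohexa-2,5-dien-1-one; 24 2-butanoyl-6-[(dimethylamino)methyl]-3,5-dihydroxy-4,4-dimethylcyclohexa-2,5-dien-1-one
Product: 26 2-butanoyl-6-({3-butanoyl-5-[(2,4-dihydroxy-3,3-dimethyl-6-oxo-5-propanoylcyclohexa-1,4-dien-1-yl)methyl]-2,4,6-trihydroxyphenyl}methyl)-3,5-dihydroxy-4,4-dimethylcyclohexa-2,5-dien-1-one (target CNP0373153.0), via methylidene trione 25 (not isolated)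
Conditions: 24 (1.1 equiv), 1,4-dioxane, 60 °C, N2 stream; dilute HCl wash
Reagents that add atoms: none
Why: Thermal loss of dimethylamine from the Mannich base should give a quinone-methide-like methylidene trione, which the only free aromatic CH of 18 captures in a Michael/Friedel–Crafts sense; neither partner has another free nucleophilic ring carbon, so oligomers are not expected.

**Compound list**

1 | methyl isobutyrate | COC(=O)C(C)C | starting material
2 | 3-chloropropanoyl chloride | O=C(Cl)CCCl | starting material
3 | methyl 5-chloro-2,2-dimethyl-3-oxopentanoate | COC(=O)C(C)(C)C(=O)CCCl | intermediate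
4 | methyl 2,2-dimethyl-3-oxopent-4-enoate | COC(=O)C(C)(C)C(=O)C=C | intermediate
5 | 1,3,5-tris(benzyloxy)benzene | c1ccc(COc2cc(OCc3ccccc3)cc(OCc3ccccc3)c2)cc1 | starting material
6 | methyl 2,2-dimethyl-3-oxo-5-[2,4,6-tris(benzyloxy)phenyl]pentanoate | COC(=O)C(C)(C)C(=O)CCc1c(OCc2ccccc2)cc(OCc2ccccc2)cc1OCc1ccccc1 | intermediate
7 | 1H-benzotriazole | c1ccc2[nH]nnc2c1 | starting material
8 | propionyl chloride | CCC(=O)Cl | starting material
9 | 1-(1H-benzotriazol-1-yl)propan-1-one (1-propanoylbenzotriazole) | CCC(=O)n1nnc2ccccc21 | intermediate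
10 | S-phenyl thioacetate | CC(=O)Sc1ccccc1 | starting material
11 | S-phenyl 3-oxopentanethioate | CCC(=O)CC(=O)Sc1ccccc1 | intermediate
12 | propionylketene (3-oxopent-1-en-1-one) | CCC(=O)C=C=O | intermediate (not isolated)
13 | methyl 2,2-dimethyl-3,5,7-trioxo-4-{[2,4,6-tris(benzyloxy)phenyl]methyl}nonanoate (racemic, enolisable) | CCC(=O)CC(=O)C(Cc1c(OCc2ccccc2)cc(OCc2ccccc2)cc1OCc1ccccc1)C(=O)C(C)(C)C(=O)OC | intermediate (not isolated)
14 | 3,5-dihydroxy-4,4-dimethyl-2-propanoyl-6-{[2,4,6-tris(benzyloxy)phenyl]methyl}cyclohexa-2,5-dien-1-one | CCC(=O)C1=C(O)C(C)(C)C(O)=C(Cc2c(OCc3ccccc3)cc(OCc3ccccc3)cc2OCc2ccccc2)C1=O | intermediate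
15 | butyric acid | CCCC(=O)O | starting material
16 | butanoic trifluoroacetic anhydride | CCCC(=O)OC(=O)C(F)(F)F | intermediate (not isolated)
17 | 2-{[3-butanoyl-2,4,6-tris(benzyloxy)phenyl]methyl}-3,5-dihydroxy-4,4-dimethyl-6-propanoylcyclohexa-2,5-dien-1-one | CCCC(=O)c1c(OCc2ccccc2)cc(OCc2ccccc2)c(CC2=C(O)C(C)(C)C(O)=C(C(=O)CC)C2=O)c1OCc1ccccc1 | intermediate
18 | 2-[(3-butanoyl-2,4,6-trihydroxyphenyl)methyl]-3,5-dihydroxy-4,4-dimethyl-6-propanoylcyclohexa-2,5-dien-1-one | CCCC(=O)c1c(O)cc(O)c(CC2=C(O)C(C)(C)C(O)=C(C(=O)CC)C2=O)c1O | intermediate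
19 | phloroglucinol | Oc1cc(O)cc(O)c1 | starting material
20 | butyryl chloride | CCCC(=O)Cl | starting material
21 | 1-(2,4,6-trihydroxyphenyl)butan-1-one | CCCC(=O)c1c(O)cc(O)cc1O | intermediate
22 | 1-(2,4,6-trihydroxy-3-methylphenyl)butan-1-one | CCCC(=O)c1c(O)cc(O)c(C)c1O | intermediate (not isolated)
23 | 2-butanoyl-3,5-dihydroxy-4,4-dimethylcyclohexa-2,5-dien-1-one (butyrylfilicinic acid) | CCCC(=O)C1=C(O)C(C)(C)C(O)=CC1=O | intermediate
24 | 2-butanoyl-6-[(dimethylamino)methyl]-3,5-dihydroxy-4,4-dimethylcyclohexa-2,5-dien-1-one | CCCC(=O)C1=C(O)C(C)(C)C(O)=C(CN(C)C)C1=O | intermediate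
25 | 2-butanoyl-3-hydroxy-4,4-dimethyl-6-methylidenecyclohex-2-ene-1,5-dione | CCCC(=O)C1=C(O)C(C)(C)C(=O)C(=C)C1=O | intermediate (not isolated)
26 | 2-butanoyl-6-({3-butanoyl-5-[(2,4-dihydroxy-3,3-dimethyl-6-oxo-5-propanoylcyclohexa-1,4-dien-1-yl)methyl]-2,4,6-trihydroxyphenyl}methyl)-3,5-dihydroxy-4,4-dimethylcyclohexa-2,5-dien-1-one | CCCC(=O)C1=C(O)C(C)(C)C(O)=C(Cc2c(O)c(CC3=C(O)C(C)(C)C(O)=C(C(=O)CC)C3=O)c(O)c(C(=O)CCC)c2O)C1=O | target

**Step count and risks**

Total step count: 12. Longest linear sequence: 7 steps (steps 1, 2, 3, 6, 7, 8, 12).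

Steps most likely to fail:

1. Step 6. The ketone enolate may be acylated on oxygen, the ketene may be consumed by the donor enolate, or the stabilised carbanion may fail to close onto the hindered ester. The fallback sets out from 6 and returns to the route at 14, forming the two ring bonds in separate, known operations. C-acetylation of the lithium enolate of 6 (LiN(i-Pr)2, THF, −78 °C; 1-acetylbenzotriazole) should give methyl 4-acetyl-2,2-dimethyl-3-oxo-5-[2,4,6-tris(benzyloxy)phenyl]pentanoate F1. Its dianion (LiN(i-Pr)2, 2.2 equiv, −78 → 0 °C) should close through the terminal acetyl carbon onto the ester in a dianion Dieckmann cyclisation to 3,5-dihydroxy-4,4-dimethyl-2-{[2,4,6-tris(benzyloxy)phenyl]methyl}cyclohexa-2,5-dien-1-one F2. C-propionylation of the only free ring carbon (propionic acid, DCC, DMAP; O-acylation then O-to-C acyl shift) should then give 14.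

2. Step 12. The existing bridge between rings B and C may cleave and recombine (retro-Michael exchange of methylene bridges), and the methylidene trione may self-condense to symmetric products. The fallback sets out from 18 and returns at 26, fixing the bridge carbon irreversibly by hydride capture. Vilsmeier formylation (POCl3, DMF, then water) at the free ring-B position of 18 should give 3-butanoyl-5-[(2,4-dihydroxy-3,3-dimethyl-6-oxo-5-propanoylcyclohexa-1,4-dien-1-yl)methyl]-2,4,6-trihydroxybenzaldehyde F3. Three-component reductive alkylation of 23 with F3 (Hantzsch ester, L-proline cat., CH2Cl2, rt: Knoevenagel condensation, then reduction of the quinone methide in the flask) should give 26.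

3. Step 7. Benzyl groups may be lost or migrate in the acidic acylation medium, and acylation of the position flanked by two benzyloxy groups may be sluggish. The fallback sets out from 14 and returns at 18, reversing the order of deprotection and acylation. Hydrogenolysis of 14 (H2, Pd/C) should give 3,5-dihydroxy-4,4-dimethyl-2-propanoyl-6-[(2,4,6-trihydroxyphenyl)methyl]cyclohexa-2,5-dien-1-one F4. Houben–Hoesch acylation of its free phloroglucinol ring with butyronitrile (ZnCl2, HCl, Et2O, 0 °C) should give the ketiminium chloride 1-{3-[(2,4-dihydroxy-3,3-dimethyl-6-oxo-5-propanoylcyclohexa-1,4-dien-1-yl)methyl]-2,4,6-trihydroxyphenyl}butan-1-iminium chloride F5, which warm water should hydrolyse to 18.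

**Further compounds**

F1 | step 6 | methyl 4-acetyl-2,2-dimethyl-3-oxo-5-[2,4,6-tris(benzyloxy)phenyl]pentanoate (racemic, enolisable) | COC(=O)C(C)(C)C(=O)C(Cc1c(OCc2ccccc2)cc(OCc2ccccc2)cc1OCc1ccccc1)C(C)=O
F2 | step 6 | 3,5-dihydroxy-4,4-dimethyl-2-{[2,4,6-tris(benzyloxy)phenyl]methyl}cyclohexa-2,5-dien-1-one | O=C1C=C(O)C(C)(C)C(O)=C1Cc1c(OCc2ccccc2)cc(OCc2ccccc2)cc1OCc1ccccc1
F3 | step 12 | 3-butanoyl-5-[(2,4-dihydroxy-3,3-dimethyl-6-oxo-5-propanoylcyclohexa-1,4-dien-1-yl)methyl]-2,4,6-trihydroxybenzaldehyde | CCCC(=O)c1c(O)c(C=O)c(O)c(CC2=C(O)C(C)(C)C(O)=C(C(=O)CC)C2=O)c1O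
F4 | step 7 | 3,5-dihydroxy-4,4-dimethyl-2-propanoyl-6-[(2,4,6-trihydroxyphenyl)methyl]cyclohexa-2,5-dien-1-one | CCC(=O)C1=C(O)C(C)(C)C(O)=C(Cc2c(O)cc(O)cc2O)C1=O
F5 | step 7 | 1-{3-[(2,4-dihydroxy-3,3-dimethyl-6-oxo-5-propanoylcyclohexa-1,4-dien-1-yl)methyl]-2,4,6-trihydroxyphenyl}butan-1-iminium chloride | CCCC(=[NH2+])c1c(O)cc(O)c(CC2=C(O)C(C)(C)C(O)=C(C(=O)CC)C2=O)c1O.[Cl-]
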